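**Plan**

1. Drimane numbering is used: C1–C10 are the decalin (ring A = C1–C5 and C10, ring B = C5–C10), C11 is the CH2O carbon on C9, C12 the methyl on C8, C13/C14 the methyls on C4, C15 the methyl on C10.
2. Retrosynthesis: cut the ether O–C11 (isofraxidin plus a primary alcohol), then C9–C11 so that C9 becomes a ketone carbon. Then cut C7=C8 and C5–C10 together, which opens both rings to an acyclic keto-enal. That chain is cut at C5=C6, C3–C4 and C1–C10 into pentan-3-one, acrolein, a prenyl unit and crotonaldehyde.
3. Enabling feature: in ring B the C7=C8 alkene carries C12 on C8 and lies next to C9, whose exocyclic C11 can be traded for a carbonyl oxygen. C12–C8–C9–C10–C15 is then simply pentan-3-one, with C10 and C8 as its two α-carbons, and C5–C6–C7 is an enal that cannot enolise because C4 is quaternary.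
4. Forward order: the chain is joined (C1–C10, then C3–C4, then C5=C6). One flask then closes ring A (Michael addition, C5–C10) and ring B (aldol condensation, C7=C8). The C9 carbonyl, the helper of that event, is exchanged for C11 by methylenation and hydroboration; ether formation and desilylation finish the route.
5. Stereochemistry: C3 comes from reagent control in an asymmetric prenylboration. C5 and C10 are relayed from C3 in the bicyclization (all-equatorial chair, trans fusion). C9 is set by hydroboration anti to the axial C15.

Key step: step 5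

Remark: the methyl-bearing carbon next to the ketone (the future C10) is formed racemic in step 1, so compounds 4, 7, 8 and 10 are carried as epimer mixtures at that centre; it becomes planar in the enolate of step 5 and is set there.

**Route**

Step 1
Reactants: 1 pentan-3-one; 2 prop-2-enal (acrolein)
Product: 4 4-methyl-5-oxoheptanal, via enamine 3 (not isolated)
Conditions: pyrrolidine, TsOH (cat.), toluene, reflux, Dean–Stark; then 2, MeCN, 0 °C to rt; then AcOH/NaOAc, H2O, rt
Reagents that add atoms: water, O
Why: Enamine Michael addition (Stork enamine reaction): the pyrrolidine enamine of the symmetrical ketone adds once to the β-carbon of acrolein and buffered hydrolysis returns the ketone, so that the 1,5-keto-aldehyde carries C15–C10–C9–C8–C12 and C1–C3 of the target, the methyl-bearing centre being formed racemic and planarised again in step 5.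

Step 2
Reactants: 4 4-methyl-5-oxoheptanal; 5 (3-methylbut-2-en-1-yl)magnesium chloride
Product: 7 (7S)-7-hydroxy-4,8,8-trimethyldec-9-en-3-one, via prenylborane 6 (not isolated)
Conditions: (+)-Ipc2BOMe [from (−)-α-pinene], 5, Et2O, −78 °C to rt; then 4, −78 °C; then NaOH, H2O2, 0 °C to rt
Reagents that add atoms: none
Why: Asymmetric allylboration with a diisopinocampheylborane: the borane formed from 5 reacts at −78 °C with the aldehyde only, through a six-membered chair transition state that joins its γ-carbon (C4) to C3, and the isopinocampheyl groups of the (−)-α-pinene series direct it to the Re face, which should give the (S)-carbinol.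

Step 3
Reactants: 7 (7S)-7-hydroxy-4,8,8-trimethyldec-9-en-3-one
Product: 8 (7S)-7-[(tert-butyldimethylsilyl)oxy]-4,8,8-trimethyldec-9-en-3-one
Conditions: TBSOTf, 2,6-lutidine, CH2Cl2, −78 to 0 °C
Reagents that add atoms: tert-butyldimethylsilyl trifluoromethanesulfonate, CC(C)(C)[Si](C)(C)OS(=O)(=O)C(F)(F)F
Why: Silylation of a hindered secondary alcohol with a silyl triflate, which removes the alkoxide that could cleave the C3–C4 bond by a retro-vinylogous aldol reaction under the basic conditions of step 5 and stops hemiketal formation with the ketone.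

Step 4
Reactants: 8 (7S)-7-[(tert-butyldimethylsilyl)oxy]-4,8,8-trimethyldec-9-en-3-one; 9 (2E)-but-2-enal (crotonaldehyde)
Product: 10 (2E,5S)-5-[(tert-butyldimethylsilyl)oxy]-4,4,8-trimethyl-9-oxoundec-2-enal
Conditions: second-generation Hoveyda–Grubbs catalyst RuCl2(H2IMes)(=CH-C6H4-2-OiPr) (5–10 mol%), 9 (5 equiv), CH2Cl2, 40 °C
Reagents that add atoms: none
Why: Olefin cross-metathesis of a hindered terminal alkene, which does not homodimerise, with an excess of an electron-poor partner should give the (E)-enal under thermodynamic control with loss of propene and adds C6 and C7.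

Step 5
Reactants: 10 (2E,5S)-5-[(tert-butyldimethylsilyl)oxy]-4,4,8-trimethyl-9-oxoundec-2-enal
Product: 13 (4aS,6S,8aS)-6-[(tert-butyldimethylsilyl)oxy]-2,5,5,8a-tetramethyl-4a,5,6,7,8,8a-hexahydronaphthalen-1(4H)-one, via keto-aldehyde 11 (not isolated), via ketol 12 (not isolated)
Conditions: KOt-Bu (0.3 equiv), t-BuOH/THF 1:1, 0.01 M, 0 to 45 °C
Reagents that add atoms: none
Why: Reversible deprotonation of the ethyl ketone gives both enolates, but only the tetrasubstituted C10 enolate can reach the enal β-carbon C5 through a six-membered transition state, so a 6-(enolexo)-exo-trig Michael addition closes ring A and forms C5–C10, after which the aldehyde released at C7 is attacked by the C8 enolate in a 6-(enolendo)-exo-trig aldol addition whose E1cB dehydration closes ring B as the C7=C8 enone. The closest known reaction type is the tandem intramolecular Michael addition/aldol condensation, a Robinson-type annulation run on a tethered keto-enal. C5 and C10 are set by the C3 silyloxy stereocentre through a chair-like transition state for ring A in which the silyloxy group, the enal arm on C5 and the enolate carbon C9 are equatorial and only the small C15 methyl is axial, which corresponds to the trans ring fusion with C15 on the face of the C3 oxygen. The step needs regioselectivity (C10 against C8 enolate, 1,4- against 1,2-attack) and facial selectivity at both termini: attack through C8 or on the carbonyl C7 would need an eight-membered ring, the quaternary C4 leaves the enal without γ-hydrogens and speeds the closure, and the Michael step stays reversible while only adducts with C6 and C9 gauche can condense, so that material should funnel to the fused enone. The racemic centre next to the ketone is erased in the enolate.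

Step 6
Reactants: 13 (4aS,6S,8aS)-6-[(tert-butyldimethylsilyl)oxy]-2,5,5,8a-tetramethyl-4a,5,6,7,8,8a-hexahydronaphthalen-1(4H)-one
Product: 14 (3S,5R,10S)-3-[(tert-butyldimethylsilyl)oxy]drima-7,9(11)-diene
Conditions: Ph3PCH3Br, KOt-Bu, toluene, 90 °C
Reagents that add atoms: methyltriphenylphosphonium bromide, C[P+](c1ccccc1)(c1ccccc1)c1ccccc1.[Br-]
Why: Wittig methylenation with the ylide generated by KOt-Bu and used hot, as for ketones next to a quaternary carbon, exchanges the C9 oxygen for C11, and since the ketone has no α-hydrogen C5 and C10 are not at risk.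

Step 7
Reactants: 14 (3S,5R,10S)-3-[(tert-butyldimethylsilyl)oxy]drima-7,9(11)-diene
Product: 15 (3S,5R,9S,10S)-3-[(tert-butyldimethylsilyl)oxy]drim-7-en-11-ol
Conditions: 9-BBN, THF, 0 °C to rt; then NaOH, H2O2, 0 °C
Reagents that add atoms: hydrogen peroxide, OO
Why: Hydroboration–oxidation: the bulky dialkylborane should add to the 1,1-disubstituted exocyclic alkene in preference to the trisubstituted ring alkene, with boron on C11 and hydrogen delivered to C9 from the α-face, anti to the axial C15 on the neighbouring C10, which sets C9 (S) with the hydroxymethyl group equatorial.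

Step 8
Reactants: 15 (3S,5R,9S,10S)-3-[(tert-butyldimethylsilyl)oxy]drim-7-en-11-ol; 16 isofraxidin (7-hydroxy-6,8-dimethoxy-2H-chromen-2-one)
Product: 17 7-{[(3S,5R,9S,10S)-3-[(tert-butyldimethylsilyl)oxy]drim-7-en-11-yl]oxy}-6,8-dimethoxy-2H-chromen-2-one
Conditions: PPh3, DIAD, THF, 0 °C to rt
Reagents that add atoms: none
Why: Mitsunobu etherification of a primary alcohol with the acidic 7-hydroxyl of the coumarin forms the O–C11 bond at a CH2 carbon, so no stereocentre is touched and the silyl ether keeps the C3 oxygen out of the reaction.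

Step 9
Reactants: 17 7-{[(3S,5R,9S,10S)-3-[(tert-butyldimethylsilyl)oxy]drim-7-en-11-yl]oxy}-6,8-dimethoxy-2H-chromen-2-one
Product: 18 7-{[(1S,4aR,6S,8aS)-6-hydroxy-2,5,5,8a-tetramethyl-1,4,4a,5,6,7,8,8a-octahydronaphthalen-1-yl]methoxy}-6,8-dimethoxy-2H-chromen-2-one (CNP0181523.1)
Conditions: HF (48% in H2O), MeCN, rt
Reagents that add atoms: none
Why: Fluoride-mediated cleavage of the silyl ether under mildly acidic conditions, which the lactone, the aryl ethers and the trisubstituted alkene should tolerate, frees the C3 hydroxyl without change at any stereocentre.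

**Compound list**

1 | pentan-3-one | CCC(=O)CC | starting material
2 | prop-2-enal (acrolein) | C=CC=O | starting material
3 | 1-(pent-2-en-3-yl)pyrrolidine (E/Z mixture) | CC=C(CC)N1CCCC1 | intermediate
4 | 4-methyl-5-oxoheptanal (racemic) | CCC(=O)C(C)CCC=O | intermediate
5 | (3-methylbut-2-en-1-yl)magnesium chloride | CC(C)=CC[Mg]Cl | starting material
6 | (3-methylbut-2-en-1-yl)diisopinocampheylborane, both isopinocampheyl groups of the (−)-α-pinene series | CC(C)=CCB([C@H]1C[C@H]2C[C@@H]([C@@H]1C)C2(C)C)[C@H]1C[C@H]2C[C@@H]([C@@H]1C)C2(C)C | intermediate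
7 | (7S)-7-hydroxy-4,8,8-trimethyldec-9-en-3-one (C4 epimers) | C=CC(C)(C)[C@@H](O)CCC(C)C(=O)CC | intermediate
8 | (7S)-7-[(tert-butyldimethylsilyl)oxy]-4,8,8-trimethyldec-9-en-3-one (C4 epimers) | C=CC(C)(C)[C@@H](O[Si](C)(C)C(C)(C)C)CCC(C)C(=O)CC | intermediate
9 | (2E)-but-2-enal (crotonaldehyde) | C/C=C/C=O | starting material
10 | (2E,5S)-5-[(tert-butyldimethylsilyl)oxy]-4,4,8-trimethyl-9-oxoundec-2-enal (C8 epimers) | O=C/C=C/C(C)(C)[C@@H](O[Si](C)(C)C(C)(C)C)CCC(C)C(=O)CC | intermediate
11 | 2-[(1S,3S,6S)-3-[(tert-butyldimethylsilyl)oxy]-2,2,6-trimethyl-6-propanoylcyclohexyl]acetaldehyde | O=CC[C@H]1C(C)(C)[C@@H](O[Si](C)(C)C(C)(C)C)CC[C@]1(C)C(=O)CC | intermediate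
12 | (4aS,6S,8aS)-6-[(tert-butyldimethylsilyl)oxy]-3-hydroxy-2,5,5,8a-tetramethyloctahydronaphthalen-1(2H)-one (C2 and C3 not assigned) | O=C1C(C)C(O)C[C@H]2C(C)(C)[C@@H](O[Si](C)(C)C(C)(C)C)CC[C@]12C | intermediate
13 | (4aS,6S,8aS)-6-[(tert-butyldimethylsilyl)oxy]-2,5,5,8a-tetramethyl-4a,5,6,7,8,8a-hexahydronaphthalen-1(4H)-one (3β-silyloxy-11-nordrim-7-en-9-one, trans-fused) | O=C1C(C)=CC[C@H]2C(C)(C)[C@@H](O[Si](C)(C)C(C)(C)C)CC[C@]12C | intermediate
14 | (3S,5R,10S)-3-[(tert-butyldimethylsilyl)oxy]drima-7,9(11)-diene | C=C1C(C)=CC[C@H]2C(C)(C)[C@@H](O[Si](C)(C)C(C)(C)C)CC[C@]12C | intermediate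
15 | (3S,5R,9S,10S)-3-[(tert-butyldimethylsilyl)oxy]drim-7-en-11-ol | OC[C@H]1C(C)=CC[C@H]2C(C)(C)[C@@H](O[Si](C)(C)C(C)(C)C)CC[C@]12C | intermediate
16 | isofraxidin (7-hydroxy-6,8-dimethoxy-2H-chromen-2-one) | COc1cc2ccc(=O)oc2c(OC)c1O | starting material
17 | 7-{[(3S,5R,9S,10S)-3-[(tert-butyldimethylsilyl)oxy]drim-7-en-11-yl]oxy}-6,8-dimethoxy-2H-chromen-2-one | COc1cc2ccc(=O)oc2c(OC)c1OC[C@H]1C(C)=CC[C@H]2C(C)(C)[C@@H](O[Si](C)(C)C(C)(C)C)CC[C@]12C | intermediate
18 | 7-{[(1S,4aR,6S,8aS)-6-hydroxy-2,5,5,8a-tetramethyl-1,4,4a,5,6,7,8,8a-octahydronaphthalen-1-yl]methoxy}-6,8-dimethoxy-2H-chromen-2-one | COc1cc2ccc(=O)oc2c(OC)c1OC[C@H]1C(C)=CC[C@H]2C(C)(C)[C@@H](O)CC[C@]12C | target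

Total step count: 9. Longest linear sequence: 9 steps (from 1 and 2 to 18; isofraxidin 16 enters at step 8).

**Steps most likely to fail**

Step 5. The Michael closure of ring A may run through the diastereomeric chair (cis fusion, or the wrong relation to C3), or retro-Michael and intermolecular aldol processes may outrun the condensation. The fallback sets out from 10 and comes back at 13. It takes the cascade apart and runs the C5–C10 bond formation under kinetic Lewis-acid control. Me3SiCl and Et3N in DMF at 80 °C should convert 10 into the more substituted silyl enol ether, (2E,5S)-5-[(tert-butyldimethylsilyl)oxy]-4,4,8-trimethyl-9-[(trimethylsilyl)oxy]undeca-2,8-dienal F1. TiCl4 in CH2Cl2 at −78 °C should then effect an intramolecular Mukaiyama–Michael addition through an open transition state to give keto-aldehyde 11, this time isolated and, if needed, freed from diastereomers. TsOH in benzene at reflux would close ring B by aldol condensation to 13.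

Step 4. Initiation and turnover at the vinyl group flanked by the quaternary carbon and the silyl ether may be slow, so that catalyst decay and self-metathesis of the aldehyde partner win. The fallback sets out from 8 and comes back at 10. Ozonolysis of 8 (O3, CH2Cl2, −78 °C; then PPh3) should give the α-quaternary aldehyde (3S)-3-[(tert-butyldimethylsilyl)oxy]-2,2,6-trimethyl-7-oxononanal F2, which cannot enolise at the new carbonyl. A Wittig reaction with (triphenylphosphoranylidene)acetaldehyde in toluene at 90 °C would then add C6 and C7 as the (E)-enal 10; the stabilised ylide should leave the ketone alone.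

Step 6. The ylide may not reach the C9 carbonyl, which is shielded by C10 and C12, and may act instead as a base (γ-deprotonation to the dienolate) or as a conjugate donor. The fallback sets out from 13 and comes back at 14. It is a Peterson olefination in two stages. Me3SiCH2Li with CeCl3 in THF at −78 °C should add 1,2 to the ketone and give the β-hydroxysilane (4aS,6S,8aS)-6-[(tert-butyldimethylsilyl)oxy]-2,5,5,8a-tetramethyl-1-[(trimethylsilyl)methyl]-1,4,4a,5,6,7,8,8a-octahydronaphthalen-1-ol F3. KH in THF would then eliminate across C9–C11 only, to give 14.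

Further compounds
F1 | step 5 | (2E,5S)-5-[(tert-butyldimethylsilyl)oxy]-4,4,8-trimethyl-9-[(trimethylsilyl)oxy]undeca-2,8-dienal | O=C/C=C/C(C)(C)[C@@H](O[Si](C)(C)C(C)(C)C)CCC(C)=C(CC)O[Si](C)(C)C
F2 | step 4 | (3S)-3-[(tert-butyldimethylsilyl)oxy]-2,2,6-trimethyl-7-oxononanal | O=CC(C)(C)[C@@H](O[Si](C)(C)C(C)(C)C)CCC(C)C(=O)CC
F3 | step 6 | (4aS,6S,8aS)-6-[(tert-butyldimethylsilyl)oxy]-2,5,5,8a-tetramethyl-1-[(trimethylsilyl)methyl]-1,4,4a,5,6,7,8,8a-octahydronaphthalen-1-ol (C1 not assigned) | C[Si](C)(C)CC1(O)C(C)=CC[C@H]2C(C)(C)[C@@H](O[Si](C)(C)C(C)(C)C)CC[C@]12C
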